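**Retrosynthetic overview**
1. Target 22 ← methyl ester 20 ← enol triflate 19 (methyl cross-coupling gives the C7 methyl and the C6=C7 alkene) ← trans-hydrindenone 17; the cyclopentene (ring B) is closed last by metathesis of diene 16.
2. 16 ← cyclohexenone 12 by anti conjugate addition (sets C3a) and branched allylation (sets C7a and C1).
3. 12 (ring A) ← cyclopentenone 10 by a one-carbon ring expansion that inserts CH2 between the carbonyl and the dienyl-bearing quaternary carbon.
4. 10 ← β-keto aldehyde 7 (two olefinations, dehydrogenation); 7 ← epoxy ketone 6 by a ring contraction (1,2-acyl shift) that builds the second quaternary centre beside the first.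
5. 6 ← Robinson enone 5 ← methyl acetoacetate, MeI and methyl vinyl ketone. Ring order: cyclohexenone 5 → cyclopentanone 7 → cyclohexenone 12 (ring A) → cyclopentene (ring B).

Assumption: compounds 1, 3, 13 and 15 and the olefination reagents are bought; for each chiral catalyst or ligand the enantiomeric series that gives the drawn configuration is meant.

**Step 1**
Reactants: 1 methyl acetoacetate
Product: 2 methyl 2-methyl-3-oxobutanoate
Conditions: MeI (1.05 equiv), K2CO3, acetone, reflux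
Reagents that add atoms: iodomethane, CI
Why: SN2 C-methylation of the β-keto ester enolate; one equivalent of MeI keeps dialkylation low.

**Step 2**
Reactants: 2 methyl 2-methyl-3-oxobutanoate; 3 but-3-en-2-one
Product: 5 methyl (1R)-1,2-dimethyl-4-oxocyclohex-2-ene-1-carboxylate, via diketo ester 4 (not isolated)
Conditions: 9-O-(9-phenanthryl)cupreidine (10 mol%), CH2Cl2, −24 °C; then p-TsOH·H2O (20 mol%), toluene, 90 °C
Reagents that add atoms: none
Why: Robinson annulation in which the cinchona-catalysed enantioselective Michael addition sets the quaternary stereocentre (later C4) and the acid-promoted aldol condensation closes the enone without touching it.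

**Step 3**
Reactants: 5 methyl (1R)-1,2-dimethyl-4-oxocyclohex-2-ene-1-carboxylate
Product: 6 methyl (1R,2R,6R)-1,2-dimethyl-5-oxo-7-oxabicyclo[4.1.0]heptane-2-carboxylate (oxirane oxygen cis to CO2Me)
Conditions: 50% aq. H2O2 (1.5 equiv), 9-amino-9-deoxy-epi-quinidine (10 mol%), CF3CO2H (20 mol%), dioxane, 40 °C
Reagents that add atoms: hydrogen peroxide, OO
Why: Iminium-activated Weitz–Scheffer (nucleophilic) epoxidation in which the amine catalyst, not the weak Me/CO2Me bias of the substrate, delivers oxygen to the face cis to the ester.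

**Step 4**
Reactants: 6 methyl (1R,2R,6R)-1,2-dimethyl-5-oxo-7-oxabicyclo[4.1.0]heptane-2-carboxylate
Product: 7 methyl (1R,2S)-2-formyl-1,2-dimethyl-3-oxocyclopentane-1-carboxylate (CHO cis to CO2Me)
Conditions: BF3·OEt2 (1.0 equiv), CH2Cl2, −20 to 0 °C
Reagents that add atoms: none
Why: Lewis-acid epoxy-ketone rearrangement (semipinacol-type 1,2-acyl shift, ring contraction): the tertiary C–O bond opens and the acyl carbon migrates anti to it with inversion, so the former β-carbon becomes the formyl-bearing quaternary centre with CHO on the former oxirane face, next to the existing quaternary carbon.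

**Step 5**
Reactants: 7 methyl (1R,2S)-2-formyl-1,2-dimethyl-3-oxocyclopentane-1-carboxylate
Product: 8 methyl (1R,2R)-1,2-dimethyl-2-[(1E)-2-methyl-3-oxoprop-1-en-1-yl]-3-oxocyclopentane-1-carboxylate
Conditions: Ph3P=C(Me)CHO (1.5 equiv), toluene, 100 °C
Reagents that add atoms: 2-(triphenylphosphoranylidene)propanal, CC(C=O)=P(c1ccccc1)(c1ccccc1)c1ccccc1
Why: Wittig olefination with a stabilised ylide gives the (E)-2-methyl enal; only the aldehyde reacts, the hindered ketone and the ester do not.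

**Step 6**
Reactants: 8 methyl (1R,2R)-1,2-dimethyl-2-[(1E)-2-methyl-3-oxoprop-1-en-1-yl]-3-oxocyclopentane-1-carboxylate
Product: 9 methyl (1R,2R)-1,2-dimethyl-2-[(1E,3E)-2-methyl-4-phenylbuta-1,3-dien-1-yl]-3-oxocyclopentane-1-carboxylate
Conditions: (EtO)2P(O)CH2Ph, KOt-Bu, THF, 0 °C; then 8, −78 to 0 °C
Reagents that add atoms: diethyl benzylphosphonate, CCOP(=O)(Cc1ccccc1)OCC
Why: Horner–Wadsworth–Emmons olefination of the enal gives the (E)-styryl alkene and completes the side chain, which from here on also serves as the large group on its carbon.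

**Step 7**
Reactants: 9 methyl (1R,2R)-1,2-dimethyl-2-[(1E,3E)-2-methyl-4-phenylbuta-1,3-dien-1-yl]-3-oxocyclopentane-1-carboxylate
Product: 10 methyl (1R,5R)-1,5-dimethyl-5-[(1E,3E)-2-methyl-4-phenylbuta-1,3-dien-1-yl]-4-oxocyclopent-2-ene-1-carboxylate
Conditions: IBX (1.5 equiv), 4-methoxypyridine N-oxide, DMSO, 25–40 °C
Reagents that add atoms: none
Why: IBX dehydrogenation of the ketone, which can enolise on one side only because the other α-carbon is quaternary.

**Step 8**
Reactants: 10 methyl (1R,5R)-1,5-dimethyl-5-[(1E,3E)-2-methyl-4-phenylbuta-1,3-dien-1-yl]-4-oxocyclopent-2-ene-1-carboxylate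
Product: 12 methyl (1R,6R)-1,6-dimethyl-6-[(1E,3E)-2-methyl-4-phenylbuta-1,3-dien-1-yl]-4-oxocyclohex-2-ene-1-carboxylate, via alpha-silyl ketone 11 (not isolated)
Conditions: Me3SiCHN2 (2 equiv), Sc(OTf)3 (10 mol%), CH2Cl2, −78 to −20 °C; then 1 M HCl, THF, 0 °C
Reagents that add atoms: (trimethylsilyl)diazomethane, C[Si](C)(C)C=[N+]=[N-]
Why: Proposed new method: Sc(OTf)3-activated 1,2-addition of the diazoalkane to the enone carbonyl gives a diazonium alkoxide in which the fully substituted, allylic sp3 α′-carbon migrates with retention and loss of N2 (the sp2 α-carbon of an enone is a poor migrating group in Lewis-acid diazoacetate homologations of cycloalkenones), so CH2 is inserted next to the quaternary carbon and ring A appears as the transposed enone after protodesilylation; the closest known reaction type is the Tiffeneau–Demjanov-type diazoalkane homologation of ketones, not yet shown for an α′-quaternary cyclopent-2-enone.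

**Step 9**
Reactants: 12 methyl (1R,6R)-1,6-dimethyl-6-[(1E,3E)-2-methyl-4-phenylbuta-1,3-dien-1-yl]-4-oxocyclohex-2-ene-1-carboxylate; 13 isopropenylmagnesium bromide
Product: 14 methyl (1R,2R,6R)-1,6-dimethyl-6-[(1E,3E)-2-methyl-4-phenylbuta-1,3-dien-1-yl]-2-(prop-1-en-2-yl)-4-[(trimethylsilyl)oxy]cyclohex-3-ene-1-carboxylate
Conditions: 13 (2 equiv), CuBr·SMe2 (20 mol%), Me3SiCl, HMPA, THF, −78 °C; Et3N quench
Reagents that add atoms: chlorotrimethylsilane, C[Si](C)(C)Cl
Why: Copper-catalysed conjugate addition with silyl trapping: with the dienyl group equatorial the ester is pseudoaxial, so axial attack comes anti to CO2Me and puts the isopropenyl group cis to the neighbouring methyl (later C3a).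

**Step 10**
Reactants: 14 methyl (1R,2R,6R)-1,6-dimethyl-6-[(1E,3E)-2-methyl-4-phenylbuta-1,3-dien-1-yl]-2-(prop-1-en-2-yl)-4-[(trimethylsilyl)oxy]cyclohex-3-ene-1-carboxylate; 15 (2E)-but-2-en-1-yl acetate
Product: 16 methyl (1R,2R,3S,6R)-3-[(2R)-but-3-en-2-yl]-1,6-dimethyl-6-[(1E,3E)-2-methyl-4-phenylbuta-1,3-dien-1-yl]-4-oxo-2-(prop-1-en-2-yl)cyclohexane-1-carboxylate
Conditions: [Ir(cod)Cl]2 (2 mol%), BINOL-derived N,N-bis(1-phenylethyl)phosphoramidite (4 mol%), CsF, ZnF2 (cat.), DME, 50 °C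
Reagents that add atoms: none
Why: Iridium-catalysed branched-selective allylic alkylation of the fluoride-released enolate: the enolate is attacked trans to the adjacent isopropenyl group (later C7a) and the ligand sets the methyl-bearing allylic carbon (later C1).

**Step 11**
Reactants: 16 methyl (1R,2R,3S,6R)-3-[(2R)-but-3-en-2-yl]-1,6-dimethyl-6-[(1E,3E)-2-methyl-4-phenylbuta-1,3-dien-1-yl]-4-oxo-2-(prop-1-en-2-yl)cyclohexane-1-carboxylate
Product: 17 methyl (1R,3aR,4R,5R,7aS)-1,3,4,5-tetramethyl-5-[(1E,3E)-2-methyl-4-phenylbuta-1,3-dien-1-yl]-7-oxo-3a,4,5,6,7,7a-hexahydro-1H-indene-4-carboxylate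
Conditions: second-generation Hoveyda–Grubbs catalyst (5 mol%), toluene (2 mM), 70 °C, argon sparge
Reagents that add atoms: none
Why: Ring-closing metathesis of the trans-disposed isopropenyl and vinyl groups gives the trisubstituted cyclopentene (ring B) with the trans ring fusion already fixed; the hindered internal diene of the side chain reacts much more slowly than the terminal alkenes.

**Step 12**
Reactants: 17 methyl (1R,3aR,4R,5R,7aS)-1,3,4,5-tetramethyl-5-[(1E,3E)-2-methyl-4-phenylbuta-1,3-dien-1-yl]-7-oxo-3a,4,5,6,7,7a-hexahydro-1H-indene-4-carboxylate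
Product: 19 methyl (1R,3aR,4R,5S,7aS)-1,3,4,5-tetramethyl-5-[(1E,3E)-2-methyl-4-phenylbuta-1,3-dien-1-yl]-7-{[(trifluoromethyl)sulfonyl]oxy}-3a,4,5,7a-tetrahydro-1H-indene-4-carboxylate, via potassium enolate 18 (not isolated)
Conditions: KN(SiMe3)2, THF, −78 °C; then PhNTf2, −78 to −20 °C
Reagents that add atoms: N-phenylbis(trifluoromethanesulfonimide), O=S(=O)(N(c1ccccc1)S(=O)(=O)C(F)(F)F)C(F)(F)F
Why: Kinetic deprotonation takes the CH2 proton and not the ring-fusion methine (a tetrasubstituted enolate at a trans ring fusion is strained), and O-triflation fixes the enol triflate at C6=C7.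

**Step 13**
Reactants: 19 methyl (1R,3aR,4R,5S,7aS)-1,3,4,5-tetramethyl-5-[(1E,3E)-2-methyl-4-phenylbuta-1,3-dien-1-yl]-7-{[(trifluoromethyl)sulfonyl]oxy}-3a,4,5,7a-tetrahydro-1H-indene-4-carboxylate
Product: 20 methyl (1R,3aR,4R,5S,7aS)-1,3,4,5,7-pentamethyl-5-[(1E,3E)-2-methyl-4-phenylbuta-1,3-dien-1-yl]-3a,4,5,7a-tetrahydro-1H-indene-4-carboxylate
Conditions: MeMgBr (1.5 equiv), Fe(acac)3 (5 mol%), THF/NMP, −20 °C
Reagents that add atoms: methylmagnesium bromide, C[Mg]Br
Why: Iron-catalysed Kumada-type cross-coupling of the alkenyl triflate installs the last methyl group without moving the alkene, and the hindered ester survives at low temperature.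

**Step 14**
Reactants: 20 methyl (1R,3aR,4R,5S,7aS)-1,3,4,5,7-pentamethyl-5-[(1E,3E)-2-methyl-4-phenylbuta-1,3-dien-1-yl]-3a,4,5,7a-tetrahydro-1H-indene-4-carboxylate
Product: 22 (1R,3aR,4R,5S,7aS)-1,3,4,5,7-pentamethyl-5-[(1E,3E)-2-methyl-4-phenylbuta-1,3-dien-1-yl]-3a,4,5,7a-tetrahydro-1H-indene-4-carboxylic acid (27-nor-zyggomphic acid B), via lithium carboxylate 21 (not isolated)
Conditions: LiI (10 equiv), pyridine, 115 °C; then 1 M HCl
Reagents that add atoms: none
Why: SN2 O-demethylation by iodide attacks the unhindered methyl group, so the doubly neopentyl ester is cleaved where saponification at the carbonyl would fail.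

**Compound list**
1 | methyl acetoacetate | CC(=O)CC(=O)OC | starting material
2 | methyl 2-methyl-3-oxobutanoate | CC(=O)C(C)C(=O)OC | intermediate
3 | but-3-en-2-one (methyl vinyl ketone) | C=CC(C)=O | starting material
4 | methyl (2R)-2-acetyl-2-methyl-5-oxohexanoate | CC(=O)[C@](C)(C(=O)OC)CCC(C)=O | intermediate
5 | methyl (1R)-1,2-dimethyl-4-oxocyclohex-2-ene-1-carboxylate | O=C1C=C(C)[C@](C)(C(=O)OC)CC1 | intermediate
6 | methyl (1R,2R,6R)-1,2-dimethyl-5-oxo-7-oxabicyclo[4.1.0]heptane-2-carboxylate | O=C1[C@@H]2O[C@]2(C)[C@](C)(C(=O)OC)CC1 | intermediate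
7 | methyl (1R,2S)-2-formyl-1,2-dimethyl-3-oxocyclopentane-1-carboxylate | O=C1CC[C@@](C)(C(=O)OC)[C@@]1(C)C=O | intermediate
8 | methyl (1R,2R)-1,2-dimethyl-2-[(1E)-2-methyl-3-oxoprop-1-en-1-yl]-3-oxocyclopentane-1-carboxylate | O=C1CC[C@@](C)(C(=O)OC)[C@@]1(C)/C=C(\C)C=O | intermediate
9 | methyl (1R,2R)-1,2-dimethyl-2-[(1E,3E)-2-methyl-4-phenylbuta-1,3-dien-1-yl]-3-oxocyclopentane-1-carboxylate | O=C1CC[C@@](C)(C(=O)OC)[C@@]1(C)/C=C(C)/C=C/c2ccccc2 | intermediate
10 | methyl (1R,5R)-1,5-dimethyl-5-[(1E,3E)-2-methyl-4-phenylbuta-1,3-dien-1-yl]-4-oxocyclopent-2-ene-1-carboxylate | O=C1C=C[C@@](C)(C(=O)OC)[C@@]1(C)/C=C(C)/C=C/c2ccccc2 | intermediate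
11 | methyl (1R,6R)-1,6-dimethyl-6-[(1E,3E)-2-methyl-4-phenylbuta-1,3-dien-1-yl]-4-oxo-5-(trimethylsilyl)cyclohex-2-ene-1-carboxylate (C5 epimers) | O=C1C=C[C@@](C)(C(=O)OC)[C@@](C)(/C=C(C)/C=C/c2ccccc2)C1[Si](C)(C)C | intermediate
12 | methyl (1R,6R)-1,6-dimethyl-6-[(1E,3E)-2-methyl-4-phenylbuta-1,3-dien-1-yl]-4-oxocyclohex-2-ene-1-carboxylate | O=C1C=C[C@@](C)(C(=O)OC)[C@@](C)(/C=C(C)/C=C/c2ccccc2)C1 | intermediate
13 | isopropenylmagnesium bromide | C=C(C)[Mg]Br | starting material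
14 | methyl (1R,2R,6R)-1,6-dimethyl-6-[(1E,3E)-2-methyl-4-phenylbuta-1,3-dien-1-yl]-2-(prop-1-en-2-yl)-4-[(trimethylsilyl)oxy]cyclohex-3-ene-1-carboxylate | C[Si](C)(C)OC1=C[C@H](C(C)=C)[C@@](C)(C(=O)OC)[C@@](C)(/C=C(C)/C=C/c2ccccc2)C1 | intermediate
15 | (2E)-but-2-en-1-yl acetate | C/C=C/COC(C)=O | starting material
16 | methyl (1R,2R,3S,6R)-3-[(2R)-but-3-en-2-yl]-1,6-dimethyl-6-[(1E,3E)-2-methyl-4-phenylbuta-1,3-dien-1-yl]-4-oxo-2-(prop-1-en-2-yl)cyclohexane-1-carboxylate | O=C1C[C@](C)(/C=C(C)/C=C/c2ccccc2)[C@](C)(C(=O)OC)[C@@H](C(C)=C)[C@@H]1[C@H](C)C=C | intermediate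
17 | methyl (1R,3aR,4R,5R,7aS)-1,3,4,5-tetramethyl-5-[(1E,3E)-2-methyl-4-phenylbuta-1,3-dien-1-yl]-7-oxo-3a,4,5,6,7,7a-hexahydro-1H-indene-4-carboxylate | O=C1C[C@](C)(/C=C(C)/C=C/c2ccccc2)[C@](C)(C(=O)OC)[C@H]2C(C)=C[C@@H](C)[C@H]12 | intermediate
18 | potassium (1R,3aR,4R,5S,7aS)-4-(methoxycarbonyl)-1,3,4,5-tetramethyl-5-[(1E,3E)-2-methyl-4-phenylbuta-1,3-dien-1-yl]-3a,4,5,7a-tetrahydro-1H-inden-7-olate | [K+].[O-]C1=C[C@](C)(/C=C(C)/C=C/c2ccccc2)[C@](C)(C(=O)OC)[C@H]2C(C)=C[C@@H](C)[C@H]12 | intermediate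
19 | methyl (1R,3aR,4R,5S,7aS)-1,3,4,5-tetramethyl-5-[(1E,3E)-2-methyl-4-phenylbuta-1,3-dien-1-yl]-7-{[(trifluoromethyl)sulfonyl]oxy}-3a,4,5,7a-tetrahydro-1H-indene-4-carboxylate | O=S(=O)(OC1=C[C@](C)(/C=C(C)/C=C/c2ccccc2)[C@](C)(C(=O)OC)[C@H]2C(C)=C[C@@H](C)[C@H]12)C(F)(F)F | intermediate
20 | methyl (1R,3aR,4R,5S,7aS)-1,3,4,5,7-pentamethyl-5-[(1E,3E)-2-methyl-4-phenylbuta-1,3-dien-1-yl]-3a,4,5,7a-tetrahydro-1H-indene-4-carboxylate | CC1=C[C@](C)(/C=C(C)/C=C/c2ccccc2)[C@](C)(C(=O)OC)[C@H]2C(C)=C[C@@H](C)[C@H]12 | intermediate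
21 | lithium (1R,3aR,4R,5S,7aS)-1,3,4,5,7-pentamethyl-5-[(1E,3E)-2-methyl-4-phenylbuta-1,3-dien-1-yl]-3a,4,5,7a-tetrahydro-1H-indene-4-carboxylate | CC1=C[C@](C)(/C=C(C)/C=C/c2ccccc2)[C@](C)(C(=O)[O-])[C@H]2C(C)=C[C@@H](C)[C@H]12.[Li+] | intermediate
22 | (1R,3aR,4R,5S,7aS)-1,3,4,5,7-pentamethyl-5-[(1E,3E)-2-methyl-4-phenylbuta-1,3-dien-1-yl]-3a,4,5,7a-tetrahydro-1H-indene-4-carboxylic acid (27-nor-zyggomphic acid B) | CC1=C[C@](C)(/C=C(C)/C=C/c2ccccc2)[C@](C)(C(=O)O)[C@H]2C(C)=C[C@@H](C)[C@H]12 | target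

**Step count**
Total: 14 steps. Longest linear sequence: 14 steps.

**Three steps most likely to fail**

Step 3 (facial control of the epoxidation; the substrate's own preference between Me and CO2Me is small and may oppose the catalyst). The fallback sets out from 5 and comes back at 6, and ties the new C–O bond to the carboxyl group. Luche reduction (NaBH4, CeCl3·7H2O, MeOH) gives methyl (1R)-4-hydroxy-1,2-dimethylcyclohex-2-ene-1-carboxylate F1. LiOH in aqueous THF gives (1R)-4-hydroxy-1,2-dimethylcyclohex-2-ene-1-carboxylic acid F2. Iodolactonisation (I2, NaHCO3, CH2Cl2/H2O, 0 °C) delivers the carboxylate oxygen from its own face and gives (1R,2R,6R)-3-hydroxy-2-iodo-1,6-dimethyl-8-oxabicyclo[4.2.0]octan-7-one F3. NaOMe in MeOH opens the lactone to the methyl ester, and the freed alkoxide displaces the anti iodide to give methyl (1R,2R,6S)-5-hydroxy-1,2-dimethyl-7-oxabicyclo[4.1.0]heptane-2-carboxylate F4. Dess–Martin periodinane then returns epoxy ketone 6.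

Step 5 (olefination of an aldehyde on a quaternary carbon flanked by a second quaternary carbon and a ketone). The fallback sets out from 7 and comes back at 8, replacing the bulky phosphorus ylide with a Peterson-type directed aldol. The lithio anion of N-tert-butyl-2-(triethylsilyl)propan-1-imine adds to the aldehyde at −78 °C and loses silanolate to give methyl (1R,2R)-2-[(1E)-3-(tert-butylimino)-2-methylprop-1-en-1-yl]-1,2-dimethyl-3-oxocyclopentane-1-carboxylate F5. Aqueous oxalic acid hydrolyses the imine to enal 8.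

Step 8 (the proposed new ring expansion; risks are slow addition to the hindered carbonyl, dipolar addition to the enone C=C, and migration of the wrong carbon). The fallback uses known chemistry, sets out from 10 and comes back at 12. Ethyl diazoacetate with BF3·OEt2 in CH2Cl2 at 0 °C, the established homologation of α,β-unsaturated ketones on their saturated side, gives 1-ethyl 3-methyl (2S,3R)-2,3-dimethyl-2-[(1E,3E)-2-methyl-4-phenylbuta-1,3-dien-1-yl]-6-oxocyclohex-4-ene-1,3-dicarboxylate F6. Krapcho dealkoxycarbonylation (LiCl, wet DMSO, 140 °C) removes only the β-keto ester group and gives 12.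

**Further compounds**
F1 | step 3 | methyl (1R)-4-hydroxy-1,2-dimethylcyclohex-2-ene-1-carboxylate (C4 epimers) | OC1C=C(C)[C@](C)(C(=O)OC)CC1
F2 | step 3 | (1R)-4-hydroxy-1,2-dimethylcyclohex-2-ene-1-carboxylic acid (C4 epimers) | OC1C=C(C)[C@](C)(C(=O)O)CC1
F3 | step 3 | (1R,2R,6R)-3-hydroxy-2-iodo-1,6-dimethyl-8-oxabicyclo[4.2.0]octan-7-one (C3 epimers) | C[C@@]12OC(=O)[C@]1(C)CCC(O)[C@H]2I
F4 | step 3 | methyl (1R,2R,6S)-5-hydroxy-1,2-dimethyl-7-oxabicyclo[4.1.0]heptane-2-carboxylate (C5 epimers) | OC1[C@@H]2O[C@]2(C)[C@](C)(C(=O)OC)CC1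
F5 | step 5 | methyl (1R,2R)-2-[(1E)-3-(tert-butylimino)-2-methylprop-1-en-1-yl]-1,2-dimethyl-3-oxocyclopentane-1-carboxylate | O=C1CC[C@@](C)(C(=O)OC)[C@@]1(C)/C=C(\C)/C=N/C(C)(C)C
F6 | step 8 | 1-ethyl 3-methyl (2S,3R)-2,3-dimethyl-2-[(1E,3E)-2-methyl-4-phenylbuta-1,3-dien-1-yl]-6-oxocyclohex-4-ene-1,3-dicarboxylate (C1 epimers) | O=C1C=C[C@@](C)(C(=O)OC)[C@@](C)(/C=C(C)/C=C/c2ccccc2)C1C(=O)OCC
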